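If a slower feed leaves the end of a flask where it was, look at which rate stands ahead: the feed of substrate, or the making of target. Here are the flasks, their readings and the question.

all flasks: gas 46 mM (held)

| charge | substrate | remark | time |
|---|---|---|---|
| ash | 0.13 M (fed, over 3.0 min) | run made earlier |  |
| birch | 0.30 M (fed, over 3.0 min) | run made earlier |  |
| Friday's | 0.20 M (fed, over 3.0 min) |  | 80 min |
| Thursday's | 0.20 M (fed, over 6.0 min) |  | 80 min |
| Saturday's | 0.20 M (fed, over 12 min) |  | 80 min |
| Wednesday's | 0.20 M (fed, over 25 min) |  | 80 min |

| run | time / min | target / % |
|---|---|---|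
| ash | 5.00 | 2.0 |
| ash | 8.00 | 5.8 |
| ash | 12.0 | 9.9 |
| ash | 20.0 | 20.6 |
| ash | 30.0 | 32.4 |
| ash | 40.0 | 41.8 |
| ash | 60.0 | 55.6 |
| birch | 3.00 | 0.2 |
| birch | 10.0 | 4.3 |
| birch | 20.0 | 12.1 |
| birch | 30.0 | 22.1 |
| birch | 40.0 | 32.4 |
| birch | 50.0 | 41.4 |
| birch | 60.0 | 49.2 |

(standard deviation of a reading: 0.3 percentage points)

- amount of target at the end, in percent of the substrate charged for Friday's, Thursday's, Saturday's, Wednesday's, in this order
- how that number moves from the first to the last of them (falls, then rises / rises, then falls / hardly changes / falls all the way / rises all the way)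

- at the start none of the gas is in solution
- "hardly changes" means that all values lie within two and a half points (for a concentration: within two and a half percent of the largest)

Turn the percentages into a pace, the rise of target in concentration per minute, and use the charge of each run for this. Birch between 30.0 min and 40.0 min makes 3.09 mM min⁻¹. Ash between 12.0 min and 20.0 min makes 1.74 mM min⁻¹. Freeze the birch figure, the faster of the two, as the ceiling pace, a rough upper mark read from scattered readings, for a charge of 0.20 M, which is smaller than birch's.

Now hold the feed against it. The feed rate is the charge over the dosing time, and Wednesday's, the longest feed, gives 8.00 mM min⁻¹. A feed rate above the ceiling pace means that substrate enters faster than target takes it up. Friday's feed gives 66.7 mM min⁻¹, and even Wednesday's feed runs ahead of the ceiling pace of 3.09 mM min⁻¹, so substrate should pile up in each flask rather than be waited for. Expect a nearly flat row, with Wednesday's lowest.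

The forecast gives 64%, 65.5%, 66.5% and 64.5%, shape rises, then falls, and says “I expect a shallow maximum near 12 min”, where this reckoning expects a flat row.

The flasks give 62.0%, 61.9%, 61.6% and 60.2%: the number hardly changes.

    substrate + partner → intermediate A (k = 0.550 M⁻¹ min⁻¹)
    substrate + partner → target (k = 1.70 M⁻¹ min⁻¹)
    substrate + partner ⇌ intermediate B (K = 60.0 M⁻¹, k = 28.0 M⁻¹ min⁻¹)
    intermediate A ⇌ intermediate C (K = 20.0, k = 0.00390 min⁻¹)
    gas ⇌ partner, rate k5*(csat - [partner]) (kL = 0.190 min⁻¹)
    substrate + intermediate C → side product (k = 0.720 M⁻¹ min⁻¹)

Wednesday's feed of 8.00 mM min⁻¹ stood above the ceiling pace of 3.09 mM min⁻¹, and at the end of that feed, at 25.0 min, the flask still held 39.1% of the charged substrate, beside partner at 0.0177 M, below the saturation value of 46 mM. In Friday's, the half-life of partner by its loss with substrate to target, the whole charge counted as there at once, is 2.0 min, shorter than the 3.65 min half-life of the way of gas across to partner, and at the end of that feed partner stood at 0.00319 M.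

The earlier runs and the new flask were generated by integration with made-up constants, noise included.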